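A direct plan would buy rings A and B as arenes and close ring C last.
It would iodinate 2,4-bis(benzyloxy)-6-hydroxyacetophenone A1 ortho to the phenol, exchange iodine for methoxide under copper catalysis (ketone A2) and oxidise the acetyl group with SeO2 to the aryl glyoxal A3.
A carbene-catalysed cross-benzoin of A3 with 2,4-bis(benzyloxy)-5-methoxybenzaldehyde A4, cyclodehydration and O-methylation would give the tetrabenzyl flavone A5, and hydrogenolysis the target.
Weakest would be the cross-benzoin/cyclisation cascade: the choice between two aldehydes (homo-benzoin, enediol scrambling, lactol forms of A3) has no precedent, so the C2–C3 bond and the closure of ring C would be left to chance on material from both branches.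
Next would be the iodination/copper methoxylation pair, which would spend two steps on one methoxy group and risk protodeiodination beside a free phenol and an enolisable ketone.
Third would be the SeO2 oxidation of an electron-rich ortho-hydroxyacetophenone, prone to over-oxidation and giving a hydrated glyoxal that is hard to dry and to dose.
The demethylation and re-benzylation needed to reach A4 would add two steps of protecting-group exchange only.

**Plan of the new route**
The retrosynthesis leaves ring C intact and cuts ring A at C5–C4a, C5–C6 and C7–C8: a Danheiser-type benzannulation of a pyranonyl(methoxy)ketene with tert-butoxyacetylene.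
Enabling feature: ring A carries the segment C5(OH)–C6(H)–C7(OH), the footprint of a ketene carbonyl plus an alkoxyacetylene, flanked by C8(OMe) and by the C4a=C8a bond it shares with the 4-pyranone ring C, which has a free C4a–H in the precursor.
The precursor is kojic acid in disguise: O1, C2, C3–O, C4=O, C4a, C8a and C8–O are its own atoms; C5 with its oxygen is CO2, and ring B is joined at C2–C1′ by Suzuki coupling.
Order of rings: B (bought arene), C (bought as kojic acid), A last and from open-chain pieces.
No arene is methoxylated, no glyoxal and no benzoin are needed, and since O1–C8a is never opened the methoxy group cannot appear at C6 instead of C8.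

Key step: step 9

Remark on the chemistry: flavone numbering (O1, C2 to C8a, C1′ to C6′) is used for the corresponding atoms of all precursors. tert-Butoxyacetylene is treated as a reagent to be made (step 8). The target is achiral; the stereocentres that appear in 12, 17, 19 and 21 are racemic and are erased in step 9.

**Step 1**
Reactants: 1 kojic acid (5-hydroxy-2-(hydroxymethyl)-4H-pyran-4-one)
Product: 2 2-bromo-3-hydroxy-6-(hydroxymethyl)-4H-pyran-4-one (6-bromokojic acid)
Conditions: NBS (1.05 equiv), MeCN, 0 °C → rt, dark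
Reagents that add atoms: N-bromosuccinimide, O=C1CCC(=O)N1Br
Why: Electrophilic bromination of the enol should go to C-6 (the future C2), the β-carbon of the 5-hydroxy enol and the site at which kojic acid takes up electrophiles; no stereocentre is formed.

**Step 2**
Reactants: 2 2-bromo-3-hydroxy-6-(hydroxymethyl)-4H-pyran-4-one
Product: 3 2-bromo-3-methoxy-6-(methoxymethyl)-4H-pyran-4-one
Conditions: MeI (8 equiv), Ag2O (3 equiv), 4 Å MS, MeCN, rt → 40 °C, dark
Reagents that add atoms: iodomethane, CI
Why: Purdie methylation should etherify the acidic enolic hydroxyl and the primary alcohol in one operation under non-basic conditions that spare the vinylogous acyl bromide; the two oxygens become O3 and O8 of the target.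

**Step 3**
Reactants: 4 2-bromo-5-hydroxy-4-methoxybenzaldehyde
Product: 6 4-bromo-6-methoxybenzene-1,3-diol, via aryl formate 5 (not isolated)
Conditions: mCPBA (1.3 equiv), CH2Cl2, 0 °C → rt; aq. NaHCO3/Na2S2O3 wash; then Et3N (0.1 equiv), MeOH, N2, rt
Reagents that add atoms: 3-chloroperoxybenzoic acid, O=C(OO)c1cccc(Cl)c1
Why: Baeyer–Villiger (Dakin-type) oxidation, in which the para-methoxy group should make the aryl group migrate to give formate 5, whose methanolysis frees the second phenol.

**Step 4**
Reactants: 6 4-bromo-6-methoxybenzene-1,3-diol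
Product: 7 1-bromo-5-methoxy-2,4-bis(methoxymethoxy)benzene
Conditions: MOMCl (2.6 equiv), i-Pr2NEt (3 equiv), CH2Cl2, 0 °C → rt
Reagents that add atoms: chloromethyl methyl ether, COCCl
Why: O-Alkylation of both phenols gives acetal ethers that should survive organolithium, cross-coupling and amide-base steps and fall together with the tert-butyl ether in the last step.

**Step 5**
Reactants: 7 1-bromo-5-methoxy-2,4-bis(methoxymethoxy)benzene
Product: 9 [5-methoxy-2,4-bis(methoxymethoxy)phenyl]boronic acid, via aryllithium 8 (not isolated)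
Conditions: n-BuLi (1.05 equiv), THF, −78 °C; B(Oi-Pr)3 (1.5 equiv), −78 → 0 °C; aq. NH4Cl
Reagents that add atoms: triisopropyl borate, CC(C)OB(OC(C)C)OC(C)C; water, O
Why: Bromine–lithium exchange at −78 °C is faster than any deprotonation, and the aryllithium 8 is trapped by the borate and hydrolysed to the boronic acid.

**Step 6**
Reactants: 3 2-bromo-3-methoxy-6-(methoxymethyl)-4H-pyran-4-one; 9 [5-methoxy-2,4-bis(methoxymethoxy)phenyl]boronic acid
Product: 10 3-methoxy-2-[5-methoxy-2,4-bis(methoxymethoxy)phenyl]-6-(methoxymethyl)-4H-pyran-4-one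
Conditions: 9 (1.3 equiv), Pd(OAc)2 (5 mol %), SPhos (2-dicyclohexylphosphino-2′,6′-dimethoxybiphenyl, 10 mol %), K3PO4 (3 equiv), toluene/H2O (10:1), 80 °C
Reagents that add atoms: none
Why: Suzuki–Miyaura coupling of a β-bromo enone (fast oxidative addition) with an electron-rich arylboronic acid should form the C2–C1′ bond, the biarylphosphine coping with the ortho substituents on both partners.

**Step 7**
Reactants: 10 3-methoxy-2-[5-methoxy-2,4-bis(methoxymethoxy)phenyl]-6-(methoxymethyl)-4H-pyran-4-one
Product: 12 2-methoxy-2-{5-methoxy-6-[5-methoxy-2,4-bis(methoxymethoxy)phenyl]-4-oxo-4H-pyran-2-yl}acetic acid (racemic), via lithium dienolate 11 (not isolated)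
Conditions: LiHMDS (1.2 equiv), THF, −78 °C; CO2 (dry gas), −78 → −30 °C; cold 0.5 M HCl to pH 3, extraction without heating; used crude
Reagents that add atoms: carbon dioxide, O=C=O
Why: γ-Deprotonation of a 2-alkyl-4-pyranone gives the extended enolate 11, which should take up CO2 at the exocyclic carbon (C8) so that the pyranone is restored (vinylogous enolate carboxylation); the new stereocentre is racemic and is erased in step 9.

**Step 8**
Reactants: 13 trichloroethylene
Product: 16 tert-butoxyacetylene (tert-butyl ethynyl ether), via (E)-1-tert-butoxy-1,2-dichloroethene 14 (not isolated), via lithium tert-butoxyacetylide 15 (not isolated)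
Conditions: KOt-Bu (1.0 equiv), THF/pentane, −70 °C → rt; n-BuLi (2.3 equiv), −78 → −40 °C; H2O, −78 °C; distilled with pentane below 30 °C, assayed and kept as a solution at −20 °C
Reagents that add atoms: potassium tert-butoxide, CC(C)(C)[O-].[K+]
Why: Dichlorovinyl ether route to ynol ethers: the alkoxide adds to dichloroacetylene formed in situ to give 14, n-BuLi effects elimination and chlorine–lithium exchange to acetylide 15, and protonation gives the terminal ynol ether.

**Step 9**
Reactants: 12 2-methoxy-2-{5-methoxy-6-[5-methoxy-2,4-bis(methoxymethoxy)phenyl]-4-oxo-4H-pyran-2-yl}acetic acid; 16 tert-butoxyacetylene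
Product: 22 7-tert-butoxy-5-hydroxy-3,8-dimethoxy-2-[5-methoxy-2,4-bis(methoxymethoxy)phenyl]-4H-chromen-4-one, via acid chloride 17 (not isolated), via pyranonyl(methoxy)ketene 18 (not isolated), via 3-tert-butoxycyclobutenone 19 (not isolated), via (Z)-dienylketene 20 (not isolated), via 4aH-chromene-4,5-dione 21 (not isolated)
Conditions: 1-chloro-N,N,2-trimethylprop-1-en-1-amine (1.1 equiv), CH2Cl2, 0 °C → rt; 16 (4 equiv), then Et3N (1.5 equiv, added over 2 h), 0 °C → rt; volatiles removed at ≤ 20 °C, toluene, filtration from Et3N·HCl; 100 °C (0.02 M)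
Reagents that add atoms: none
Why: Proposed new method: Et3N dehydrochlorinates acid chloride 17 to the pyranonyl(methoxy)ketene 18, whose carbonyl carbon (the future C5) bonds to the nucleophilic CH terminus of ynol ether 16 and whose α-carbon (C8) bonds to the oxygen-bearing alkyne carbon in a [2+2] cycloaddition, so that cyclobutenone 19 already has C6–H between the two oxygenated carbons and O7 next to C8–OMe. On heating, 19 should open by a conrotatory 4π electrocyclic reaction in which the donor methoxy group on C8 rotates outward and the pyranone therefore inward, giving the (Z)-dienylketene 20 (the (E)-isomer would revert through 19). Ring A then closes by a thermal 6π electrocyclisation of 20 onto C4a of the pyranone C4a=C8a bond (C5–C4a bond), and the doubly activated C4a–H of 21 enolises to the chelated 5-hydroxy phenol; ring C is never opened, so the methoxy group cannot end up at C6. The closest known reaction type is the Danheiser benzannulation of vinylketenes with alkoxy- or siloxyalkynes, supported by the [2+2] cycloaddition of acid-chloride-derived ketenes with ethoxyacetylene and the thermal ring expansion of 4-aryl-4-alkoxycyclobutenones; what has not been shown is an alkoxy(heteroaryl)ketene made by dehydrochlorination and a 4-pyranone C=C bond as the 2π component. The selectivity needed is cycloaddition ahead of ketene dimerisation and of retro-ene loss of isobutene from 16, which slow addition of base into excess 16 below 25 °C and removal of 16 before heating should secure. The stereocentres of 19 (C8) and 21 (C4a) are racemic and are erased on aromatisation, so no stereocontrol is required.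

**Step 10**
Reactants: 22 7-tert-butoxy-5-hydroxy-3,8-dimethoxy-2-[5-methoxy-2,4-bis(methoxymethoxy)phenyl]-4H-chromen-4-one
Product: 23 5,7-dihydroxy-2-(2,4-dihydroxy-5-methoxyphenyl)-3,8-dimethoxy-4H-chromen-4-one (5,7,2′,4′-tetrahydroxy-3,8,5′-trimethoxyflavone)
Conditions: HCl (3 M in MeOH), THF co-solvent, 50 °C
Reagents that add atoms: none
Why: Acid-catalysed acetal exchange should remove both methoxymethyl groups and SN1 cleavage the tert-butyl aryl ether, with methanol trapping the cations, while the aryl methyl ethers and the flavone are stable; the product has no stereocentre.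

**Compound list**
1 | kojic acid, 5-hydroxy-2-(hydroxymethyl)-4H-pyran-4-one | OCc1cc(=O)c(O)co1 | starting material
2 | 2-bromo-3-hydroxy-6-(hydroxymethyl)-4H-pyran-4-one | OCc1cc(=O)c(O)c(Br)o1 | intermediate
3 | 2-bromo-3-methoxy-6-(methoxymethyl)-4H-pyran-4-one | COCc1cc(=O)c(OC)c(Br)o1 | intermediate
4 | 2-bromo-5-hydroxy-4-methoxybenzaldehyde | COc1cc(Br)c(C=O)cc1O | starting material
5 | 2-bromo-5-hydroxy-4-methoxyphenyl formate (formed in the flask) | COc1cc(Br)c(OC=O)cc1O | intermediate
6 | 4-bromo-6-methoxybenzene-1,3-diol | COc1cc(Br)c(O)cc1O | intermediate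
7 | 1-bromo-5-methoxy-2,4-bis(methoxymethoxy)benzene | COCOc1cc(OCOC)c(OC)cc1Br | intermediate
8 | [5-methoxy-2,4-bis(methoxymethoxy)phenyl]lithium (formed in the flask) | COCOc1cc(OCOC)c(OC)cc1[Li] | intermediate
9 | [5-methoxy-2,4-bis(methoxymethoxy)phenyl]boronic acid | COCOc1cc(OCOC)c(OC)cc1B(O)O | intermediate
10 | 3-methoxy-2-[5-methoxy-2,4-bis(methoxymethoxy)phenyl]-6-(methoxymethyl)-4H-pyran-4-one | COCc1cc(=O)c(OC)c(-c2cc(OC)c(OCOC)cc2OCOC)o1 | intermediate
11 | lithium 3-methoxy-2-[5-methoxy-2,4-bis(methoxymethoxy)phenyl]-6-(methoxymethylidene)-6H-pyran-4-olate (extended enolate, exocyclic geometry undefined, formed in the flask) | [Li]OC1=CC(=COC)OC(c2cc(OC)c(OCOC)cc2OCOC)=C1OC | intermediate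
12 | 2-methoxy-2-{5-methoxy-6-[5-methoxy-2,4-bis(methoxymethoxy)phenyl]-4-oxo-4H-pyran-2-yl}acetic acid (racemic) | COC(C(=O)O)c1cc(=O)c(OC)c(-c2cc(OC)c(OCOC)cc2OCOC)o1 | intermediate
13 | trichloroethylene | ClC=C(Cl)Cl | starting material
14 | (E)-1-tert-butoxy-1,2-dichloroethene (formed in the flask) | CC(C)(C)O/C(Cl)=C\Cl | intermediate
15 | lithium tert-butoxyacetylide (formed in the flask) | [Li]C#COC(C)(C)C | intermediate
16 | tert-butoxyacetylene | C#COC(C)(C)C | intermediate
17 | 2-methoxy-2-{5-methoxy-6-[5-methoxy-2,4-bis(methoxymethoxy)phenyl]-4-oxo-4H-pyran-2-yl}acetyl chloride (racemic, formed in the flask) | COC(C(=O)Cl)c1cc(=O)c(OC)c(-c2cc(OC)c(OCOC)cc2OCOC)o1 | intermediate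
18 | 2-methoxy-2-{5-methoxy-6-[5-methoxy-2,4-bis(methoxymethoxy)phenyl]-4-oxo-4H-pyran-2-yl}ethen-1-one (ketene, formed in the flask) | COC(=C=O)c1cc(=O)c(OC)c(-c2cc(OC)c(OCOC)cc2OCOC)o1 | intermediate
19 | 3-tert-butoxy-4-methoxy-4-{5-methoxy-6-[5-methoxy-2,4-bis(methoxymethoxy)phenyl]-4-oxo-4H-pyran-2-yl}cyclobut-2-en-1-one (racemic, formed in the flask) | COC1(c2cc(=O)c(OC)c(-c3cc(OC)c(OCOC)cc3OCOC)o2)C(=O)C=C1OC(C)(C)C | intermediate
20 | (3Z)-3-tert-butoxy-4-methoxy-4-{5-methoxy-6-[5-methoxy-2,4-bis(methoxymethoxy)phenyl]-4-oxo-4H-pyran-2-yl}buta-1,3-dien-1-one (dienylketene, formed in the flask) | O=C=C/C(OC(C)(C)C)=C(/OC)c1cc(=O)c(OC)c(-c2cc(OC)c(OCOC)cc2OCOC)o1 | intermediate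
21 | 7-tert-butoxy-3,8-dimethoxy-2-[5-methoxy-2,4-bis(methoxymethoxy)phenyl]-4aH-chromene-4,5-dione (racemic keto tautomer, formed in the flask) | COC1=C(c2cc(OC)c(OCOC)cc2OCOC)OC2=C(OC)C(OC(C)(C)C)=CC(=O)C2C1=O | intermediate
22 | 7-tert-butoxy-5-hydroxy-3,8-dimethoxy-2-[5-methoxy-2,4-bis(methoxymethoxy)phenyl]-4H-chromen-4-one | COc1c(-c2cc(OC)c(OCOC)cc2OCOC)oc2c(OC)c(OC(C)(C)C)cc(O)c2c1=O | intermediate
23 | 5,7-dihydroxy-2-(2,4-dihydroxy-5-methoxyphenyl)-3,8-dimethoxy-4H-chromen-4-one | COc1cc(-c2oc3c(OC)c(O)cc(O)c3c(=O)c2OC)c(O)cc1O | target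

**Count**
Total: 10 steps. Longest linear sequence: 7 steps (steps 3, 4, 5, 6, 7, 9 and 10, from 2-bromo-5-hydroxy-4-methoxybenzaldehyde).

**Steps most likely to fail**

Step 9. Dimerisation or amine-induced oligomerisation of ketene 18 may outrun the cycloaddition, or the tert-butyl ynol ether may fragment thermally before it is consumed. The fallback uses known chemistry and closes ring C last; it sets out from bromide 7 and returns at target 23. Bromine–lithium exchange (n-BuLi, −78 °C) and formylation with DMF would give 5-methoxy-2,4-bis(methoxymethoxy)benzaldehyde F1. Claisen–Schmidt condensation (KOH, EtOH) with the 3-methoxy ketone A2 of the direct plan would give the (E)-chalcone F2. Algar–Flynn–Oyamada oxidation (H2O2, NaOH, MeOH, 0 °C, kept cold to hold back aurone formation) would give the flavonol F3, and methylation (MeI, K2CO3, acetone) the 3-methyl ether F4. Hydrogenolysis (H2, Pd/C, EtOAc/MeOH) would give the 5,7-diol F5, and HCl in MeOH the target 23.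

Step 7. CO2 may attack the ring α-carbon of the extended enolate, or the vinylogous β-keto acid may decarboxylate during acidification. The fallback sets out from 2 and returns at 12. Selective methylation of the enolic hydroxyl (MeI, K2CO3, acetone) would give 2-bromo-6-(hydroxymethyl)-3-methoxy-4H-pyran-4-one F6. Suzuki coupling with 9 under the conditions of step 6 would give 6-(hydroxymethyl)-3-methoxy-2-[5-methoxy-2,4-bis(methoxymethoxy)phenyl]-4H-pyran-4-one F7. Oxidation with MnO2 (CH2Cl2, rt) would give 5-methoxy-6-[5-methoxy-2,4-bis(methoxymethoxy)phenyl]-4-oxo-4H-pyran-2-carbaldehyde F8. A Jocic–Reeve reaction (CHBr3, KOH, MeOH, 0 °C) would convert the aldehyde in one operation into the α-methoxy acid 12.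

Step 2. Etherification of the primary alcohol may stay incomplete, or silver may assist loss of the bromide. The fallback sets out from 1 and returns at 3. SOCl2 would give 2-(chloromethyl)-5-hydroxy-4H-pyran-4-one F9, and NaOMe in MeOH would give 5-hydroxy-2-(methoxymethyl)-4H-pyran-4-one F10. Bromination with NBS as in step 1 would give 2-bromo-3-hydroxy-6-(methoxymethyl)-4H-pyran-4-one F11, and MeI/K2CO3 in acetone would methylate the enolic hydroxyl to give 3.

**Further compounds**
F1 | step 9 | 5-methoxy-2,4-bis(methoxymethoxy)benzaldehyde | COCOc1cc(OCOC)c(OC)cc1C=O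
F2 | step 9 | (E)-1-[4,6-bis(benzyloxy)-2-hydroxy-3-methoxyphenyl]-3-[5-methoxy-2,4-bis(methoxymethoxy)phenyl]prop-2-en-1-one | COCOc1cc(OCOC)c(OC)cc1/C=C/C(=O)c1c(O)c(OC)c(OCc2ccccc2)cc1OCc1ccccc1
F3 | step 9 | 5,7-bis(benzyloxy)-3-hydroxy-8-methoxy-2-[5-methoxy-2,4-bis(methoxymethoxy)phenyl]-4H-chromen-4-one | COCOc1cc(OCOC)c(OC)cc1-c1oc2c(OC)c(OCc3ccccc3)cc(OCc3ccccc3)c2c(=O)c1O
F4 | step 9 | 5,7-bis(benzyloxy)-3,8-dimethoxy-2-[5-methoxy-2,4-bis(methoxymethoxy)phenyl]-4H-chromen-4-one | COCOc1cc(OCOC)c(OC)cc1-c1oc2c(OC)c(OCc3ccccc3)cc(OCc3ccccc3)c2c(=O)c1OC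
F5 | step 9 | 5,7-dihydroxy-3,8-dimethoxy-2-[5-methoxy-2,4-bis(methoxymethoxy)phenyl]-4H-chromen-4-one | COCOc1cc(OCOC)c(OC)cc1-c1oc2c(OC)c(O)cc(O)c2c(=O)c1OC
F6 | step 7 | 2-bromo-6-(hydroxymethyl)-3-methoxy-4H-pyran-4-one | OCc1cc(=O)c(OC)c(Br)o1
F7 | step 7 | 6-(hydroxymethyl)-3-methoxy-2-[5-methoxy-2,4-bis(methoxymethoxy)phenyl]-4H-pyran-4-one | OCc1cc(=O)c(OC)c(-c2cc(OC)c(OCOC)cc2OCOC)o1
F8 | step 7 | 5-methoxy-6-[5-methoxy-2,4-bis(methoxymethoxy)phenyl]-4-oxo-4H-pyran-2-carbaldehyde | O=Cc1cc(=O)c(OC)c(-c2cc(OC)c(OCOC)cc2OCOC)o1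
F9 | step 2 | 2-(chloromethyl)-5-hydroxy-4H-pyran-4-one | ClCc1cc(=O)c(O)co1
F10 | step 2 | 5-hydroxy-2-(methoxymethyl)-4H-pyran-4-one | COCc1cc(=O)c(O)co1
F11 | step 2 | 2-bromo-3-hydroxy-6-(methoxymethyl)-4H-pyran-4-one | COCc1cc(=O)c(O)c(Br)o1
A1 | direct plan | 1-[2,4-bis(benzyloxy)-6-hydroxyphenyl]ethan-1-one | CC(=O)c1c(O)cc(OCc2ccccc2)cc1OCc1ccccc1
A2 | direct plan | 1-[4,6-bis(benzyloxy)-2-hydroxy-3-methoxyphenyl]ethan-1-one | CC(=O)c1c(O)c(OC)c(OCc2ccccc2)cc1OCc1ccccc1
A3 | direct plan | 2-[4,6-bis(benzyloxy)-2-hydroxy-3-methoxyphenyl]-2-oxoacetaldehyde | O=CC(=O)c1c(O)c(OC)c(OCc2ccccc2)cc1OCc1ccccc1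
A4 | direct plan | 2,4-bis(benzyloxy)-5-methoxybenzaldehyde | COc1cc(C=O)c(OCc2ccccc2)cc1OCc1ccccc1
A5 | direct plan | 5,7-bis(benzyloxy)-2-[2,4-bis(benzyloxy)-5-methoxyphenyl]-3,8-dimethoxy-4H-chromen-4-one | COc1cc(-c2oc3c(OC)c(OCc4ccccc4)cc(OCc4ccccc4)c3c(=O)c2OC)c(OCc2ccccc2)cc1OCc1ccccc1
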